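**Plan**

Ring atoms are called C1 (C(OMe)(prenyl)), C2 (ring C=O), C3 (C‑acyl), C4 (C–OH), C5 (C‑prenyl), C6 (C–OH next to C1). The retrosynthesis cuts, in this order: both CH=CMe2 ends (cross‑metathesis), the C1–CH2 bond (Claisen, back to an aryl ether on O2), the C3–acyl bond (Friedel–Crafts), then the ring bonds C2–C3 and C4–C5.
Enabling feature: the ring is a dearomatised 1,2,3,5‑tetraoxygenated benzene. C2, C5, C6, C1 (C–O, C‑alkyl, C–O, C–O) have the pattern of a squarate‑derived 2‑alkyl‑3,4‑dialkoxycyclobutenone, and C3–C4 (CH, C–O) that of an alkoxyalkyne.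
Forward: dimethyl squarate gives the four‑membered ring carrying allyl (future C5) and OMe (future C1). Ethoxyacetylene expands it by two carbons to the six‑membered ring, a phenol whose only free OH is on C2. Then follow C3 acylation, O2 etherification, Claisen dearomatisation, double metathesis and enol ether hydrolysis.
Stereochemistry: the single stereocentre C1 (S) comes from commercial (R)‑but‑3‑en‑2‑ol, by Mitsunobu inversion to the (S)‑aryl ether and 1,3‑chirality transfer through the chair Claisen transition state.

Key step: step 4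

Remark: the target is handled as the tautomer drawn (ketone at C2, enols at C4 and C6); the ring tautomers interconvert and do not affect C1. Compounds 3, 5, 6, 9 and 11 are racemic, and their stereocentres are destroyed before C1 is set. The labels C1–C6 refer to the target ring as defined above, not to the locants in compound names.

**Route**

Step 1
Reactants: 1 dimethyl squarate (3,4-dimethoxycyclobut-3-ene-1,2-dione); 2 allylmagnesium bromide
Product: 4 3-allyl-4-methoxycyclobut-3-ene-1,2-dione, via carbinol adduct 3 (not isolated)
Conditions: THF, −78 °C; 2 M HCl quench, then conc. HCl (cat.), CH2Cl2, 23 °C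
Reagents that add atoms: none
Why: The Grignard reagent should add 1,2 to one squarate carbonyl at low temperature, and acid then ionises the tertiary carbinol with loss of methanol (squarate‑to‑cyclobutenedione transposition), which places the allyl group on the future C5; no stereocentre is carried on.

Step 2
Reactants: 4 3-allyl-4-methoxycyclobut-3-ene-1,2-dione
Product: 5 2-allyl-4-hydroxy-3-methoxycyclobut-2-en-1-one
Conditions: NaBH4, CeCl3·7H2O, MeOH, −78 °C
Reagents that add atoms: none
Why: Luche 1,2‑reduction should take place at the more electrophilic carbonyl, the one attached to the methoxy‑bearing carbon, because the other carbonyl is a deactivated vinylogous ester (the site organolithium reagents also attack in such diones); the new carbinol centre is racemic and is erased in step 4.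

Step 3
Reactants: 5 2-allyl-4-hydroxy-3-methoxycyclobut-2-en-1-one
Product: 6 2-allyl-3,4-dimethoxycyclobut-2-en-1-one
Conditions: MeI, Ag2O, MeCN, 23 °C, dark
Reagents that add atoms: iodomethane, CI
Why: Purdie methylation (Ag2O‑promoted O‑alkylation) should etherify the secondary carbinol under near‑neutral conditions that the acid‑ and base‑labile 4‑hydroxycyclobutenone tolerates; this methoxy group becomes the C1 methoxy of the target.

Step 4
Reactants: 6 2-allyl-3,4-dimethoxycyclobut-2-en-1-one; 7 ethoxyacetylene
Product: 12 4-allyl-5-ethoxy-2,3-dimethoxyphenol, via vinylketene 8 (not isolated), via vinylcyclobutenone 9 (not isolated), via dienylketene 10 (not isolated), via cyclohexadienone 11 (not isolated)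
Conditions: 7 (3 equiv), toluene, 80 → 110 °C, sealed tube
Reagents that add atoms: none
Why: Heating should open 6 by a conrotatory 4π electrocyclic reaction (4‑methoxy group rotating outward) to vinylketene 8, whose ketene C=C bond adds the electron‑rich alkyne 7 in a [2+2] cycloaddition to give 2‑vinylcyclobutenone 9; a second 4π opening gives dienylketene 10, disrotatory 6π electrocyclisation gives dienone 11, and enolisation gives phenol 12. The closest known reaction type is the Danheiser benzannulation of cyclobutenones with alkoxyalkynes. Two rings are closed: the four‑membered ring of 9 by ketene–alkyne [2+2] cycloaddition and the six‑membered ring by 6π electrocyclisation between the ketene carbon (C2) and the methoxy‑bearing diene terminus (C1), so that the original four‑membered ring C2–C5–C6–C1 ends up enlarged by the alkyne carbons C3 and C4 inserted between C2 and C5. No stereocentre is formed, and the racemic centre of 6 is erased at the first ring opening. The selectivity needed is the orientation of the alkyne, which polarity secures (the nucleophilic CH carbon of the ynol ether bonds to the electrophilic ketene carbon, so OEt ends meta to the new hydroxyl), and the allyl‑inward ketene from 9 is unproductive and can re‑close to 9 while the vinyl‑inward isomer is consumed. The substrate therefore delivers a ring with every position differentiated: the only free hydroxyl on C2 next to the C1 methoxy carbon and the only free CH at C3.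

Step 5
Reactants: 12 4-allyl-5-ethoxy-2,3-dimethoxyphenol; 13 3-phenylpropanoyl chloride
Product: 14 1-(3-allyl-2-ethoxy-6-hydroxy-4,5-dimethoxyphenyl)-3-phenylpropan-1-one
Conditions: TiCl4, CH2Cl2, 0 → 23 °C
Reagents that add atoms: none
Why: Friedel–Crafts ortho‑acylation through the titanium phenoxide (direct C‑acylation, or O‑acylation followed by Fries shift) can only reach C3, the single unsubstituted and most activated ring position, and the terminal alkene and the alkyl ethers should tolerate TiCl4 at or below room temperature.

Step 6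
Reactants: 14 1-(3-allyl-2-ethoxy-6-hydroxy-4,5-dimethoxyphenyl)-3-phenylpropan-1-one; 15 (R)-but-3-en-2-ol
Product: 16 1-{3-allyl-6-[(2S)-but-3-en-2-yloxy]-2-ethoxy-4,5-dimethoxyphenyl}-3-phenylpropan-1-one
Conditions: PPh3, diisopropyl azodicarboxylate, toluene, 0 → 23 °C
Reagents that add atoms: none
Why: Mitsunobu etherification should proceed by SN2 displacement of the activated carbinol by the only free phenol (made acidic by the ortho acyl group) with inversion, turning the (R)‑alcohol into the (S)‑configured aryl but‑3‑en‑2‑yl ether.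

Step 7
Reactants: 16 1-{3-allyl-6-[(2S)-but-3-en-2-yloxy]-2-ethoxy-4,5-dimethoxyphenyl}-3-phenylpropan-1-one
Product: 17 (6S)-4-allyl-6-[(2E)-but-2-en-1-yl]-3-ethoxy-5,6-dimethoxy-2-(3-phenylpropanoyl)cyclohexa-2,4-dien-1-one
Conditions: toluene, 100 °C
Reagents that add atoms: none
Why: Aromatic Claisen [3,3]‑sigmatropic rearrangement through a chair transition state with the methyl group pseudo‑equatorial should transfer the (S)‑carbinol configuration to the new quaternary centre C1 as (S) with an (E)‑but‑2‑enyl group; the allyl terminus should go to the methoxy‑bearing ortho carbon C1 rather than to C3, which is shielded by the twisted acyl group and whose product would lose the vinylogous‑ester conjugation, and because the para carbon C5 is substituted the dienone cannot re‑aromatise.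

Step 8
Reactants: 17 (6S)-4-allyl-6-[(2E)-but-2-en-1-yl]-3-ethoxy-5,6-dimethoxy-2-(3-phenylpropanoyl)cyclohexa-2,4-dien-1-one
Product: 18 (6S)-3-ethoxy-5,6-dimethoxy-4,6-bis(3-methylbut-2-en-1-yl)-2-(3-phenylpropanoyl)cyclohexa-2,4-dien-1-one
Conditions: 2-methylbut-2-ene (large excess), second-generation Hoveyda–Grubbs catalyst (5 mol%), CH2Cl2, 40 °C
Reagents that add atoms: 2-methylbut-2-ene, CC=C(C)C
Why: Olefin cross‑metathesis with excess 2‑methylbut‑2‑ene should exchange the terminal CH2 of the allyl group and the CHCH3 end of the butenyl group for isopropylidene, giving both prenyl groups in one operation without touching the quaternary stereocentre.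

Step 9
Reactants: 18 (6S)-3-ethoxy-5,6-dimethoxy-4,6-bis(3-methylbut-2-en-1-yl)-2-(3-phenylpropanoyl)cyclohexa-2,4-dien-1-one
Product: 19 (6S)-3,5-dihydroxy-6-methoxy-4,6-bis(3-methylbut-2-en-1-yl)-2-(3-phenylpropanoyl)cyclohexa-2,4-dien-1-one (target)
Conditions: 1 M HCl, THF, 23 °C
Reagents that add atoms: water, O
Why: Acid hydrolysis of the two vinylogous esters (addition of water at C4 and C6, loss of ethanol and methanol) should release the enolised β‑triketone, while the C1 methoxy group, an ordinary alkyl ether on a carbon flanked by two carbonyl carbons, and the quaternary stereocentre are untouched.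

**Compound list**

1 | dimethyl squarate (3,4-dimethoxycyclobut-3-ene-1,2-dione) | COC1=C(OC)C(=O)C1=O | starting material
2 | allylmagnesium bromide | C=CC[Mg]Br | starting material
3 | 4-allyl-4-hydroxy-2,3-dimethoxycyclobut-2-en-1-one (racemic) | COC1=C(OC)C(O)(CC=C)C1=O | intermediate
4 | 3-allyl-4-methoxycyclobut-3-ene-1,2-dione | COC1=C(CC=C)C(=O)C1=O | intermediate
5 | 2-allyl-4-hydroxy-3-methoxycyclobut-2-en-1-one (racemic) | COC1=C(CC=C)C(=O)C1O | intermediate
6 | 2-allyl-3,4-dimethoxycyclobut-2-en-1-one (racemic) | COC1C(OC)=C(CC=C)C1=O | intermediate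
7 | ethoxyacetylene | CCOC#C | starting material
8 | (Z)-2-allyl-3,4-dimethoxybuta-1,3-dien-1-one (vinylketene) | O=C=C(CC=C)/C(OC)=C/OC | intermediate
9 | 4-allyl-4-[(Z)-1,2-dimethoxyvinyl]-3-ethoxycyclobut-2-en-1-one (racemic) | O=C1C=C(OCC)C1(CC=C)/C(OC)=C/OC | intermediate
10 | 4-allyl-3-ethoxy-5,6-dimethoxyhexa-1,3,5-trien-1-one (dienylketene) | O=C=C/C(OCC)=C(CC=C)\C(OC)=C\OC | intermediate
11 | 4-allyl-3-ethoxy-5,6-dimethoxycyclohexa-2,4-dien-1-one (racemic) | O=C1C=C(OCC)C(CC=C)=C(OC)C1OC | intermediate
12 | 4-allyl-5-ethoxy-2,3-dimethoxyphenol | Oc1cc(OCC)c(CC=C)c(OC)c1OC | intermediate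
13 | 3-phenylpropanoyl chloride | O=C(Cl)CCc1ccccc1 | starting material
14 | 1-(3-allyl-2-ethoxy-6-hydroxy-4,5-dimethoxyphenyl)-3-phenylpropan-1-one | CCOc1c(CC=C)c(OC)c(OC)c(O)c1C(=O)CCc1ccccc1 | intermediate
15 | (R)-but-3-en-2-ol | C[C@@H](O)C=C | starting material
16 | 1-{3-allyl-6-[(2S)-but-3-en-2-yloxy]-2-ethoxy-4,5-dimethoxyphenyl}-3-phenylpropan-1-one | CCOc1c(CC=C)c(OC)c(OC)c(O[C@@H](C)C=C)c1C(=O)CCc1ccccc1 | intermediate
17 | (6S)-4-allyl-6-[(2E)-but-2-en-1-yl]-3-ethoxy-5,6-dimethoxy-2-(3-phenylpropanoyl)cyclohexa-2,4-dien-1-one | CO[C@]1(C/C=C/C)C(=O)C(C(=O)CCc2ccccc2)=C(OCC)C(CC=C)=C1OC | intermediate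
18 | (6S)-3-ethoxy-5,6-dimethoxy-4,6-bis(3-methylbut-2-en-1-yl)-2-(3-phenylpropanoyl)cyclohexa-2,4-dien-1-one | CO[C@]1(CC=C(C)C)C(=O)C(C(=O)CCc2ccccc2)=C(OCC)C(CC=C(C)C)=C1OC | intermediate
19 | (6S)-3,5-dihydroxy-6-methoxy-4,6-bis(3-methylbut-2-en-1-yl)-2-(3-phenylpropanoyl)cyclohexa-2,4-dien-1-one | CO[C@]1(CC=C(C)C)C(=O)C(C(=O)CCc2ccccc2)=C(O)C(CC=C(C)C)=C1O | target

**Step count and risks**

Total step count: 9. Longest linear sequence: 9 steps (1 → 19).

Steps most likely to fail:

Step 4. The vinylketene may be captured too slowly by the alkyne, so that ketene dimerisation or acylation of the product phenol takes over. After the second ring opening the allyl group may also be trapped by the ketene in an intramolecular [2+2] reaction. The fallback sets out from 4 and comes back at 12; it keeps the four‑to‑six ring expansion but makes it fully intramolecular. Dione 4 is treated at −78 °C with 1‑tert‑butoxyvinyllithium (tert‑butyl vinyl ether, t‑BuLi, THF), which adds to the same carbonyl as the hydride of step 2. The lithium alkoxide is methylated in the flask with MeOTf to give 2-allyl-4-(1-tert-butoxyvinyl)-3,4-dimethoxycyclobut-2-en-1-one F1. Heating in toluene at 110 °C should cause 4π opening (methoxy outward), 6π closure and enolisation to 2-allyl-5-tert-butoxy-3,4-dimethoxyphenol F2, whose free hydroxyl is on C4. O‑Ethylation (EtI, K2CO3, acetone) gives 1-allyl-4-tert-butoxy-2-ethoxy-5,6-dimethoxybenzene F3, and TFA in CH2Cl2 at 0 °C removes the tert‑butyl group to give 12.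

Step 7. The butenyl group may migrate to the acyl‑bearing ortho carbon C3 or move on by a Cope shift to C5, and ionisation of the secondary allylic ether may erode the chirality transfer. The fallback sets out from 14 and comes back at 19; it unveils the C4 hydroxyl before the sigmatropic step so that a strong hydrogen bond to the ketone locks the acyl group in conjugation and makes attack at C3 costly. BCl3 (CH2Cl2, −78 °C) should remove only the ethyl group ortho to the ketone, by chelation, to give 1-(3-allyl-2,6-dihydroxy-4,5-dimethoxyphenyl)-3-phenylpropan-1-one F4. A Mitsunobu reaction with one equivalent of 15 should take the C2 hydroxyl, the less hindered one and the one not held by the ketone, to give 1-{3-allyl-6-[(2S)-but-3-en-2-yloxy]-2-hydroxy-4,5-dimethoxyphenyl}-3-phenylpropan-1-one F5. Claisen rearrangement (toluene, 80–100 °C) gives (6S)-4-allyl-6-[(2E)-but-2-en-1-yl]-3-hydroxy-5,6-dimethoxy-2-(3-phenylpropanoyl)cyclohexa-2,4-dien-1-one F6. Cross‑metathesis as in step 8 gives (6S)-3-hydroxy-5,6-dimethoxy-4,6-bis(3-methylbut-2-en-1-yl)-2-(3-phenylpropanoyl)cyclohexa-2,4-dien-1-one F7, and hydrolysis of the remaining C6 enol methyl ether (1 M HCl, THF) gives 19.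

Step 6. The hindered, hydrogen‑bonded phenol may react slowly, and SN2′ attack or partial ionisation of the activated allylic alcohol would give the linear ether or lower the enantiomeric purity. The fallback sets out from 14 and comes back at 16; it creates the ether stereocentre by catalysis instead of by inversion of a bought carbinol. The sodium phenoxide of 14 (NaH, THF) is allylated with (E)‑but‑2‑enyl methyl carbonate under [Ir(cod)Cl]2 and the enantiomer of a chiral phosphoramidite ligand that delivers the (S)‑ether; this should give the branched ether 16 directly. This fallback makes no compound outside the list: none F0.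

**Further compounds**

F1 | step 4 | 2-allyl-4-(1-tert-butoxyvinyl)-3,4-dimethoxycyclobut-2-en-1-one (racemic) | COC1=C(CC=C)C(=O)C1(OC)C(=C)OC(C)(C)C
F2 | step 4 | 2-allyl-5-tert-butoxy-3,4-dimethoxyphenol | Oc1cc(OC(C)(C)C)c(OC)c(OC)c1CC=C
F3 | step 4 | 1-allyl-4-tert-butoxy-2-ethoxy-5,6-dimethoxybenzene | CCOc1cc(OC(C)(C)C)c(OC)c(OC)c1CC=C
F4 | step 7 | 1-(3-allyl-2,6-dihydroxy-4,5-dimethoxyphenyl)-3-phenylpropan-1-one | Oc1c(CC=C)c(OC)c(OC)c(O)c1C(=O)CCc1ccccc1
F5 | step 7 | 1-{3-allyl-6-[(2S)-but-3-en-2-yloxy]-2-hydroxy-4,5-dimethoxyphenyl}-3-phenylpropan-1-one | Oc1c(CC=C)c(OC)c(OC)c(O[C@@H](C)C=C)c1C(=O)CCc1ccccc1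
F6 | step 7 | (6S)-4-allyl-6-[(2E)-but-2-en-1-yl]-3-hydroxy-5,6-dimethoxy-2-(3-phenylpropanoyl)cyclohexa-2,4-dien-1-one | CO[C@]1(C/C=C/C)C(=O)C(C(=O)CCc2ccccc2)=C(O)C(CC=C)=C1OC
F7 | step 7 | (6S)-3-hydroxy-5,6-dimethoxy-4,6-bis(3-methylbut-2-en-1-yl)-2-(3-phenylpropanoyl)cyclohexa-2,4-dien-1-one | CO[C@]1(CC=C(C)C)C(=O)C(C(=O)CCc2ccccc2)=C(O)C(CC=C(C)C)=C1OC
F0 | step 6 | none | none
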